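## Retrosynthetic overview

1. The γ-lactone is closed last, by lactonisation of the C6 hydroxyl onto the C12 methyl ester after global desilylation.
2. The ten-membered carbocycle is closed before that, at C3–C4, by a nickel/chromium-catalysed Nozaki–Hiyama–Kishi coupling of a (Z)-alkenyl iodide with a cis-epoxy aldehyde; this sets C3.
3. The open chain comes from C7–C8 union of fragment A (C8 aldehyde, C1–C3 and C8–C10) with fragment B (allyl bromide, C4–C7 and C11–C13) by Barbier 2-(methoxycarbonyl)allylation, then C8 angeloylation.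
4. Fragment A: (Z)-but-2-ene-1,4-diol, Sharpless epoxidation (the epoxide is the first ring formed), then chelation-controlled amide-enolate addition to the epoxy methyl ketone (sets C10).
5. Fragment B: but-2-yn-1-ol and methyl propiolate via (Z)-3-iodobut-2-enal, asymmetric alkynylation (sets C6) and a new directed anti-hydroalumination/hydroxymethylation (sets the C7=C11 geometry).

Locants and abbreviations: germacrane-type labels are used (C1/C2 epoxide, C3 carbinol, C4=C5, C6 lactone oxygen, C7, C8 angelate, C10 carbinol, C11–C13 acrylate, C14/C15 methyls); PMB = 4-methoxybenzyl, TBS = tert-butyldimethylsilyl, TES = triethylsilyl, Ang = (2Z)-2-methylbut-2-enoyl.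

Assumption: (R,R)-ProPhenol is taken to give the 4S alcohol 18; if the sense is opposite, the (S,S) ligand is used.

## Route

Step 1
Reactants: 1 (Z)-but-2-ene-1,4-diol
Product: 2 (Z)-4-(PMB-oxy)but-2-en-1-ol
Conditions: NaH (1 equiv), PMBCl (1 equiv), Bu4NI (cat.), 1 (3 equiv), THF/DMF, 0 → 23 °C
Reagents that add atoms: 4-methoxybenzyl chloride, COc1ccc(CCl)cc1
Why: Williamson etherification with the diol in excess gives the mono-ether; no stereocentre is formed.

Step 2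
Reactants: 2 (Z)-4-(PMB-oxy)but-2-en-1-ol
Product: 3 [(2S,3R)-3-(PMB-oxymethyl)oxiran-2-yl]methanol
Conditions: Ti(OiPr)4, L-(+)-diisopropyl tartrate, tBuOOH, 4 Å MS, CH2Cl2, −20 °C
Reagents that add atoms: tert-butyl hydroperoxide, CC(C)(C)OO
Why: Sharpless asymmetric epoxidation of the Z-allylic alcohol; the L-(+)-tartrate titanium complex delivers oxygen to one face and gives the cis-(2S,3R)-epoxide, which is C1/C2 of the target.

Step 3
Reactants: 3 [(2S,3R)-3-(PMB-oxymethyl)oxiran-2-yl]methanol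
Product: 5 1-[(2S,3R)-3-(PMB-oxymethyl)oxiran-2-yl]ethan-1-ol (both carbinol epimers), via epoxy aldehyde 4 (not isolated)
Conditions: (COCl)2, DMSO, CH2Cl2, −78 °C; Et3N; then MeMgBr (5 equiv), THF, −78 → 0 °C
Reagents that add atoms: methylmagnesium bromide, C[Mg]Br
Why: Swern oxidation followed by Grignard addition in the same flask avoids isolating the labile cis-epoxy aldehyde; the new carbinol centre is oxidised in the next step.

Step 4
Reactants: 5 1-[(2S,3R)-3-(PMB-oxymethyl)oxiran-2-yl]ethan-1-ol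
Product: 6 1-[(2R,3R)-3-(PMB-oxymethyl)oxiran-2-yl]ethan-1-one
Conditions: Dess–Martin periodinane, NaHCO3, CH2Cl2, 0 → 23 °C
Reagents that add atoms: none
Why: buffered Dess–Martin oxidation gives the methyl ketone without epimerising the epoxide carbon.

Step 5
Reactants: 6 1-[(2R,3R)-3-(PMB-oxymethyl)oxiran-2-yl]ethan-1-one; 7 N-methoxy-N-methylacetamide
Product: 9 (3R)-3-hydroxy-N-methoxy-N-methyl-3-[(2R,3R)-3-(PMB-oxymethyl)oxiran-2-yl]butanamide, via lithium amide enolate 8 (not isolated)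
Conditions: 7, LiN(iPr)2, THF, −78 °C; then 6 premixed with MgBr2·OEt2, CH2Cl2, −78 °C
Reagents that add atoms: none
Why: aldol-type addition under Cram chelate control (magnesium bridges the ketone and epoxide oxygens, the enolate attacks the face away from the second epoxide carbon) sets the tertiary carbinol C10 as R.

Step 6
Reactants: 9 (3R)-3-hydroxy-N-methoxy-N-methyl-3-[(2R,3R)-3-(PMB-oxymethyl)oxiran-2-yl]butanamide
Product: 10 (3R)-N-methoxy-N-methyl-3-[(2R,3R)-3-(PMB-oxymethyl)oxiran-2-yl]-3-(TES-oxy)butanamide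
Conditions: TESOTf, 2,6-lutidine, CH2Cl2, −78 → 0 °C
Reagents that add atoms: triethylsilyl trifluoromethanesulfonate, CC[Si](CC)(CC)OS(=O)(=O)C(F)(F)F
Why: silyl triflate silylation protects the tertiary alcohol, which blocks retro-aldol cleavage and later lactol formation.

Step 7
Reactants: 10 (3R)-N-methoxy-N-methyl-3-[(2R,3R)-3-(PMB-oxymethyl)oxiran-2-yl]-3-(TES-oxy)butanamide
Product: 11 (3R)-3-[(2R,3R)-3-(PMB-oxymethyl)oxiran-2-yl]-3-(TES-oxy)butanal
Conditions: iBu2AlH, THF, −78 °C; aq. potassium sodium tartrate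
Reagents that add atoms: none
Why: Weinreb amide reduction stops at the aldehyde through the stable chelated tetrahedral intermediate; the epoxide is inert at −78 °C.

Step 8
Reactants: 12 but-2-yn-1-ol
Product: 14 (Z)-3-iodobut-2-en-1-ol, via cyclic alkenylalanate 13 (not isolated)
Conditions: NaAlH2(OCH2CH2OMe)2, THF, 0 → 23 °C; EtOAc; then I2, −78 °C
Reagents that add atoms: iodine, II
Why: hydroxyl-directed anti-hydroalumination puts aluminium on the distal carbon, and iodinolysis with retention gives the Z iodide (iodine cis to CH2OH).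

Step 9
Reactants: 14 (Z)-3-iodobut-2-en-1-ol
Product: 15 (Z)-3-iodobut-2-enal
Conditions: MnO2, CH2Cl2, 23 °C, dark
Reagents that add atoms: none
Why: allylic oxidation with MnO2 is neutral and keeps the Z geometry; the enal is used at once.

Step 10
Reactants: 15 (Z)-3-iodobut-2-enal; 16 methyl propiolate
Product: 18 methyl (4S,5Z)-4-hydroxy-6-iodohept-5-en-2-ynoate, via methylzinc alkynylide 17 (not isolated)
Conditions: 16, Me2Zn (3 equiv), (R,R)-ProPhenol (10 mol %), Ph3P=O (20 mol %), PhMe, 0 °C; then 15, 4 °C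
Reagents that add atoms: none
Why: ProPhenol–zinc-catalysed enantioselective alkynylation of an enal (Trost-type) sets the C6 carbinol by catalyst control.

Step 11
Reactants: 18 methyl (4S,5Z)-4-hydroxy-6-iodohept-5-en-2-ynoate
Product: 20 methyl (2E,4R,5Z)-4-hydroxy-2-(hydroxymethyl)-6-iodohepta-2,5-dienoate, via chelated alkenylalanate 19 (not isolated)
Conditions: NaAlH2(OCH2CH2OMe)2 (1.1 equiv), THF, −78 °C; then monomeric CH2O (from cracked paraformaldehyde), −78 → −40 °C; aq. potassium sodium tartrate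
Reagents that add atoms: formaldehyde, C=O
Why: Proposed new method: alkoxide-directed anti-hydroalumination of a γ-hydroxy ynoate followed by C-hydroxymethylation of the alanate, in which the aluminium alkoxide delivers hydride to C7 and aluminium to C11 inside a five-membered oxa-aluminacycle, so that the C11–Al bond is held cis to C6 and substitution by formaldehyde with retention forms C11–C13 with C13 cis to C6 (the geometry that later gives the cis-fused lactone), the alkenyl iodide being inert at −78 °C; the closest known reaction types are the anti-reduction of γ-hydroxy ynoates to E-enoates by protonolysis of the same alanate, the hydride/iodine sequence of step 8, and the hydroxymethylation of alkenylalanates with formaldehyde.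

Step 12
Reactants: 20 methyl (2E,4R,5Z)-4-hydroxy-2-(hydroxymethyl)-6-iodohepta-2,5-dienoate
Product: 21 methyl (2E,4R,5Z)-4-(TBS-oxy)-2-(TBS-oxymethyl)-6-iodohepta-2,5-dienoate
Conditions: TBSCl (3 equiv), imidazole, DMF, 0 → 23 °C
Reagents that add atoms: tert-butyldimethylsilyl chloride, CC(C)(C)[Si](C)(C)Cl
Why: bis-silylation protects both alcohols and removes the risk of dihydrofuran formation in the later bromination.

Step 13
Reactants: 21 methyl (2E,4R,5Z)-4-(TBS-oxy)-2-(TBS-oxymethyl)-6-iodohepta-2,5-dienoate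
Product: 22 methyl (2E,4R,5Z)-4-(TBS-oxy)-2-(hydroxymethyl)-6-iodohepta-2,5-dienoate
Conditions: HF·pyridine, pyridine, THF, 0 °C
Reagents that add atoms: none
Why: buffered fluoride cleaves the primary allylic silyl ether much faster than the secondary one.

Step 14
Reactants: 22 methyl (2E,4R,5Z)-4-(TBS-oxy)-2-(hydroxymethyl)-6-iodohepta-2,5-dienoate
Product: 23 methyl (2Z,4R,5Z)-2-(bromomethyl)-4-(TBS-oxy)-6-iodohepta-2,5-dienoate
Conditions: CBr4, PPh3, CH2Cl2, −20 → 0 °C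
Reagents that add atoms: carbon tetrabromide, BrC(Br)(Br)Br
Why: Appel bromination of the primary allylic alcohol gives the bromide with the alkene geometry unchanged (the Z descriptor arises only from the priority of CH2Br).

Step 15
Reactants: 11 (3R)-3-[(2R,3R)-3-(PMB-oxymethyl)oxiran-2-yl]-3-(TES-oxy)butanal; 23 methyl (2Z,4R,5Z)-2-(bromomethyl)-4-(TBS-oxy)-6-iodohepta-2,5-dienoate
Product: 24 methyl (3R,4R,6R)-3-[(1R,2Z)-1-(TBS-oxy)-3-iodobut-2-en-1-yl]-4-hydroxy-2-methylidene-6-[(2R,3R)-3-(PMB-oxymethyl)oxiran-2-yl]-6-(TES-oxy)heptanoate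
Conditions: In powder (2 equiv), 23 (1.3 equiv), THF/H2O (1:1), 23 °C
Reagents that add atoms: none
Why: indium Barbier 2-(alkoxycarbonyl)allylation through a closed chair transition state, in which the Z bromide places the C6 substituent axial to give the 7,8-syn adduct and the C6 silyloxy centre (C–H eclipsing the alkene, attack anti to the alkenyl group) fixes C7 relative to C6; the alkenyl iodide is inert and the hydroxy ester is isolated without lactonisation.

Step 16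
Reactants: 24 methyl (3R,4R,6R)-3-[(1R,2Z)-1-(TBS-oxy)-3-iodobut-2-en-1-yl]-4-hydroxy-2-methylidene-6-[(2R,3R)-3-(PMB-oxymethyl)oxiran-2-yl]-6-(TES-oxy)heptanoate; 25 angelic acid, (2Z)-2-methylbut-2-enoic acid
Product: 27 methyl (3R,4R,6R)-4-(Ang-oxy)-3-[(1R,2Z)-1-(TBS-oxy)-3-iodobut-2-en-1-yl]-2-methylidene-6-[(2R,3R)-3-(PMB-oxymethyl)oxiran-2-yl]-6-(TES-oxy)heptanoate, via angelic 2,4,6-trichlorobenzoic anhydride 26 (not isolated)
Conditions: 25, 2,4,6-trichlorobenzoyl chloride, Et3N, PhMe, 23 °C; then 24, DMAP, PhMe, 23 → 40 °C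
Reagents that add atoms: none
Why: Yamaguchi esterification through the mixed anhydride transfers the angeloyl group without Z to E isomerisation and faster than the hydroxy ester can lactonise.

Step 17
Reactants: 27 methyl (3R,4R,6R)-4-(Ang-oxy)-3-[(1R,2Z)-1-(TBS-oxy)-3-iodobut-2-en-1-yl]-2-methylidene-6-[(2R,3R)-3-(PMB-oxymethyl)oxiran-2-yl]-6-(TES-oxy)heptanoate
Product: 28 methyl (3R,4R,6R)-4-(Ang-oxy)-3-[(1R,2Z)-1-(TBS-oxy)-3-iodobut-2-en-1-yl]-6-[(2R,3R)-3-(hydroxymethyl)oxiran-2-yl]-2-methylidene-6-(TES-oxy)heptanoate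
Conditions: DDQ, CH2Cl2/H2O (18:1), 0 °C
Reagents that add atoms: none
Why: oxidative PMB cleavage is selective for the electron-rich benzyl ether and leaves silyl ethers, esters, epoxide and alkenyl iodide untouched.

Step 18
Reactants: 28 methyl (3R,4R,6R)-4-(Ang-oxy)-3-[(1R,2Z)-1-(TBS-oxy)-3-iodobut-2-en-1-yl]-6-[(2R,3R)-3-(hydroxymethyl)oxiran-2-yl]-2-methylidene-6-(TES-oxy)heptanoate
Product: 29 methyl (3R,4R,6R)-4-(Ang-oxy)-3-[(1R,2Z)-1-(TBS-oxy)-3-iodobut-2-en-1-yl]-6-[(2R,3S)-3-formyloxiran-2-yl]-2-methylidene-6-(TES-oxy)heptanoate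
Conditions: Dess–Martin periodinane, NaHCO3, CH2Cl2, 0 °C; used crude
Reagents that add atoms: none
Why: buffered Dess–Martin oxidation gives the cis-epoxy aldehyde without epimerisation.

Step 19
Reactants: 29 methyl (3R,4R,6R)-4-(Ang-oxy)-3-[(1R,2Z)-1-(TBS-oxy)-3-iodobut-2-en-1-yl]-6-[(2R,3S)-3-formyloxiran-2-yl]-2-methylidene-6-(TES-oxy)heptanoate
Product: 30 methyl 2-[(1R,2R,3R,4Z,6S,7R,8R,10R)-8-(Ang-oxy)-6-(TBS-oxy)-1,2-epoxy-3-hydroxy-4,10-dimethyl-10-(TES-oxy)cyclodec-4-en-7-yl]prop-2-enoate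
Conditions: CrCl2 (20 mol %), N-[2-(4-isopropyl-4,5-dihydrooxazol-2-yl)-6-methoxyphenyl]methanesulfonamide (22 mol %, enantiomer matched to the substrate), Et3N (40 mol %), NiCl2·(2,9-dimethyl-1,10-phenanthroline) (5 mol %), Mn powder (3 equiv), Cp2ZrCl2 (1.5 equiv), LiCl, MeCN, 23 °C, syringe-pump addition to 2 mM
Reagents that add atoms: none
Why: catalytic asymmetric Nozaki–Hiyama–Kishi macrocyclisation forms C3–C4 with retention of the Z alkene geometry, and Felkin–Anh addition anti to the epoxide C–O bond, reinforced by the sulfonamide ligand, gives the 3R carbinol.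

Step 20
Reactants: 30 methyl 2-[(1R,2R,3R,4Z,6S,7R,8R,10R)-8-(Ang-oxy)-6-(TBS-oxy)-1,2-epoxy-3-hydroxy-4,10-dimethyl-10-(TES-oxy)cyclodec-4-en-7-yl]prop-2-enoate
Product: 32 (1R,2R,3R,4Z,6S,7R,8R,10R)-8-(Ang-oxy)-1,2-epoxy-3,10-dihydroxygermacra-4,11(13)-dien-12,6-olide (CNP0351240.2), via desilylated hydroxy ester 31 (not isolated)
Conditions: HF·pyridine, pyridine, THF, 0 → 23 °C; then pyridinium p-toluenesulfonate (cat.), CH2Cl2, 23 °C
Reagents that add atoms: none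
Why: buffered fluoride removes both silyl groups and the freed C6 hydroxyl, cis to the acrylate on C7, lactonises onto the methyl ester to give the cis-fused α-methylene-γ-butyrolactone with no stereocentre touched.

## Compound list

1 | (Z)-but-2-ene-1,4-diol | OC/C=C\CO | starting material
2 | (Z)-4-(PMB-oxy)but-2-en-1-ol | COc1ccc(COC/C=C\CO)cc1 | intermediate
3 | [(2S,3R)-3-(PMB-oxymethyl)oxiran-2-yl]methanol | COc1ccc(COC[C@H]2O[C@H]2CO)cc1 | intermediate
4 | (2R,3R)-3-(PMB-oxymethyl)oxirane-2-carbaldehyde | COc1ccc(COC[C@H]2O[C@H]2C=O)cc1 | intermediate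
5 | 1-[(2S,3R)-3-(PMB-oxymethyl)oxiran-2-yl]ethan-1-ol, carbinol epimers | COc1ccc(COC[C@H]2O[C@H]2C(C)O)cc1 | intermediate
6 | 1-[(2R,3R)-3-(PMB-oxymethyl)oxiran-2-yl]ethan-1-one | COc1ccc(COC[C@H]2O[C@H]2C(C)=O)cc1 | intermediate
7 | N-methoxy-N-methylacetamide | CC(=O)N(C)OC | starting material
8 | lithium 1-[methoxy(methyl)amino]ethen-1-olate | [Li]OC(=C)N(C)OC | intermediate
9 | (3R)-3-hydroxy-N-methoxy-N-methyl-3-[(2R,3R)-3-(PMB-oxymethyl)oxiran-2-yl]butanamide | COc1ccc(COC[C@H]2O[C@H]2[C@](C)(O)CC(=O)N(C)OC)cc1 | intermediate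
10 | (3R)-N-methoxy-N-methyl-3-[(2R,3R)-3-(PMB-oxymethyl)oxiran-2-yl]-3-(TES-oxy)butanamide | COc1ccc(COC[C@H]2O[C@H]2[C@](C)(O[Si](CC)(CC)CC)CC(=O)N(C)OC)cc1 | intermediate
11 | (3R)-3-[(2R,3R)-3-(PMB-oxymethyl)oxiran-2-yl]-3-(TES-oxy)butanal | COc1ccc(COC[C@H]2O[C@H]2[C@](C)(O[Si](CC)(CC)CC)CC=O)cc1 | intermediate
12 | but-2-yn-1-ol | CC#CCO | starting material
13 | sodium 2,2-bis(2-methoxyethoxy)-3-methyl-2,5-dihydro-1,2-oxaluminol-2-uide | [Na+].COCCO[Al-]1(OCCOC)OCC=C1C | intermediate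
14 | (Z)-3-iodobut-2-en-1-ol | C/C(I)=C/CO | intermediate
15 | (Z)-3-iodobut-2-enal | C/C(I)=C/C=O | intermediate
16 | methyl propiolate | C#CC(=O)OC | starting material
17 | methyl 3-(methylzincio)prop-2-ynoate | C[Zn]C#CC(=O)OC | intermediate
18 | methyl (4S,5Z)-4-hydroxy-6-iodohept-5-en-2-ynoate | C/C(I)=C/[C@H](O)C#CC(=O)OC | intermediate
19 | sodium oxa-aluminacycle from 18 (Al on C2 and on the C4 oxygen, bis(2-methoxyethoxy)) | [Na+].COCCO[Al-]1(OCCOC)O[C@@H](/C=C(/C)I)C=C1C(=O)OC | intermediate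
20 | methyl (2E,4R,5Z)-4-hydroxy-2-(hydroxymethyl)-6-iodohepta-2,5-dienoate | C/C(I)=C/[C@H](O)/C=C(\CO)C(=O)OC | intermediate
21 | methyl (2E,4R,5Z)-4-(TBS-oxy)-2-(TBS-oxymethyl)-6-iodohepta-2,5-dienoate | C/C(I)=C/[C@H](O[Si](C)(C)C(C)(C)C)/C=C(\CO[Si](C)(C)C(C)(C)C)C(=O)OC | intermediate
22 | methyl (2E,4R,5Z)-4-(TBS-oxy)-2-(hydroxymethyl)-6-iodohepta-2,5-dienoate | C/C(I)=C/[C@H](O[Si](C)(C)C(C)(C)C)/C=C(\CO)C(=O)OC | intermediate
23 | methyl (2Z,4R,5Z)-2-(bromomethyl)-4-(TBS-oxy)-6-iodohepta-2,5-dienoate | C/C(I)=C/[C@H](O[Si](C)(C)C(C)(C)C)/C=C(\CBr)C(=O)OC | intermediate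
24 | methyl (3R,4R,6R)-3-[(1R,2Z)-1-(TBS-oxy)-3-iodobut-2-en-1-yl]-4-hydroxy-2-methylidene-6-[(2R,3R)-3-(PMB-oxymethyl)oxiran-2-yl]-6-(TES-oxy)heptanoate | C=C(C(=O)OC)[C@@H]([C@@H](O[Si](C)(C)C(C)(C)C)/C=C(/C)I)[C@H](O)C[C@@](C)(O[Si](CC)(CC)CC)[C@@H]1O[C@@H]1COCc1ccc(OC)cc1 | intermediate
25 | angelic acid, (2Z)-2-methylbut-2-enoic acid | C/C=C(/C)C(=O)O | starting material
26 | (2Z)-2-methylbut-2-enoic 2,4,6-trichlorobenzoic anhydride | C/C=C(/C)C(=O)OC(=O)c1c(Cl)cc(Cl)cc1Cl | intermediate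
27 | 4-O-angelate of 24 | C=C(C(=O)OC)[C@@H]([C@@H](O[Si](C)(C)C(C)(C)C)/C=C(/C)I)[C@H](OC(=O)/C(C)=C\C)C[C@@](C)(O[Si](CC)(CC)CC)[C@@H]1O[C@@H]1COCc1ccc(OC)cc1 | intermediate
28 | primary alcohol from 27, (2R,3R)-3-(hydroxymethyl)oxiranyl | C=C(C(=O)OC)[C@@H]([C@@H](O[Si](C)(C)C(C)(C)C)/C=C(/C)I)[C@H](OC(=O)/C(C)=C\C)C[C@@](C)(O[Si](CC)(CC)CC)[C@@H]1O[C@@H]1CO | intermediate
29 | epoxy aldehyde from 28, (2R,3S)-3-formyloxiranyl | C=C(C(=O)OC)[C@@H]([C@@H](O[Si](C)(C)C(C)(C)C)/C=C(/C)I)[C@H](OC(=O)/C(C)=C\C)C[C@@](C)(O[Si](CC)(CC)CC)[C@@H]1O[C@@H]1C=O | intermediate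
30 | methyl 2-[(1R,2R,3R,4Z,6S,7R,8R,10R)-8-(Ang-oxy)-6-(TBS-oxy)-1,2-epoxy-3-hydroxy-4,10-dimethyl-10-(TES-oxy)cyclodec-4-en-7-yl]prop-2-enoate | C=C(C(=O)OC)[C@H]1[C@@H](O[Si](C)(C)C(C)(C)C)/C=C(/C)[C@@H](O)[C@H]2O[C@H]2[C@](C)(O[Si](CC)(CC)CC)C[C@H]1OC(=O)/C(C)=C\C | intermediate
31 | methyl 2-[(1R,2R,3R,4Z,6S,7S,8R,10R)-8-(Ang-oxy)-1,2-epoxy-3,6,10-trihydroxy-4,10-dimethylcyclodec-4-en-7-yl]prop-2-enoate | C=C(C(=O)OC)[C@H]1[C@@H](O)/C=C(/C)[C@@H](O)[C@H]2O[C@H]2[C@](C)(O)C[C@H]1OC(=O)/C(C)=C\C | intermediate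
32 | (1R,2R,3R,4Z,6S,7R,8R,10R)-8-(Ang-oxy)-1,2-epoxy-3,10-dihydroxygermacra-4,11(13)-dien-12,6-olide (CNP0351240.2) | C=C1C(=O)O[C@H]2/C=C(/C)[C@@H](O)[C@H]3O[C@H]3[C@](C)(O)C[C@@H](OC(=O)/C(C)=C\C)[C@@H]12 | target

## Step count and risks

Total steps: 20. Longest linear sequence: 13 (steps 1–7 then 15–20, or steps 8–14 then 15–20), which is 65 % of the total.

**Step 11 (the proposed new step).** The alanate may only be protonated (giving the E-enoate), may lose its geometry through an oxygen-bound allenolate, or may over-reduce. The fallback uses known chemistry, sets out from 15 and comes back at 23. An (S)-selective hydroxynitrile lyase (Hevea brasiliensis) with HCN in buffered MTBE gives (2S,3Z)-2-hydroxy-4-iodopent-3-enenitrile F1. TBSCl and imidazole give (2S,3Z)-2-(TBS-oxy)-4-iodopent-3-enenitrile F2. iBu2AlH at −78 °C and hydrolysis of the imine give (2S,3Z)-2-(TBS-oxy)-4-iodopent-3-enal F3. A Morita–Baylis–Hillman reaction with methyl acrylate and DABCO gives methyl 2-[(2S,3Z)-2-(TBS-oxy)-1-hydroxy-4-iodopent-3-en-1-yl]prop-2-enoate F4 (both carbinol epimers converge). NBS with Me2S then brominates with allylic transposition to the bromide 23.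

**Step 15 (fragment union).** The 7,8-syn relationship is dependable, but the face of C7 is set only by the C6 silyloxy centre and may be low or reversed. The fallback reverses the order of the two couplings, sets out from 10 and 21, and comes back at 31.
- DDQ on 10 gives (3R)-3-[(2R,3R)-3-(hydroxymethyl)oxiran-2-yl]-N-methoxy-N-methyl-3-(TES-oxy)butanamide F5, and Dess–Martin oxidation gives the (2R,3S)-formyloxirane aldehyde F6.
- Intermolecular Nozaki–Hiyama–Kishi coupling of F6 with 21 (NiCl2 cat., CrCl2, DMSO) gives the (3R)-allylic alcohol F7, and TBSOTf with 2,6-lutidine gives its 3-O-TBS ether F8.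
- Cp2Zr(H)Cl reduces the Weinreb amide to the C8 aldehyde F9, buffered HF·pyridine frees the primary allylic alcohol F10, and CBr4/PPh3 gives the allylic bromide F11.
- Indium in THF/H2O at 2 mM closes the ten-membered ring at C7–C8 by intramolecular Barbier allylation (the ring closure precedented for germacranolides), where ring constraints rather than C6 alone fix the face, giving the macrocyclic hydroxy ester F12.
- Yamaguchi esterification gives the 8-O-angelate F13, and HF·pyridine removes the three silyl groups to give 31, which lactonises to 32 as in step 20.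

**Step 19 (ten-membered ring closure).** The flexible open chain may oligomerise, or the alkenylnickel species may add to the acrylate. The fallback forms the lactone first so that the cis-fused bicycle holds the two chain ends together; it sets out from 27 and comes back at 32. HF·pyridine gives the desilylated hydroxy ester F14, which lactonises (pyridinium p-toluenesulfonate) to the cis-fused α-methylene lactone F15. DDQ gives the primary alcohol F16, and Dess–Martin oxidation gives the epoxy aldehyde F17. The nickel/chromium-catalysed coupling of step 19 on F17 then closes the carbocycle and gives 32 directly.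

## Further compounds

F1 | step 11 | (2S,3Z)-2-hydroxy-4-iodopent-3-enenitrile | C/C(I)=C/[C@H](O)C#N
F2 | step 11 | (2S,3Z)-2-(TBS-oxy)-4-iodopent-3-enenitrile | C/C(I)=C/[C@H](O[Si](C)(C)C(C)(C)C)C#N
F3 | step 11 | (2S,3Z)-2-(TBS-oxy)-4-iodopent-3-enal | C/C(I)=C/[C@H](O[Si](C)(C)C(C)(C)C)C=O
F4 | step 11 | methyl 2-[(2S,3Z)-2-(TBS-oxy)-1-hydroxy-4-iodopent-3-en-1-yl]prop-2-enoate, C1 epimers | C/C(I)=C/[C@H](O[Si](C)(C)C(C)(C)C)C(O)C(=C)C(=O)OC
F5 | step 15 | (3R)-3-[(2R,3R)-3-(hydroxymethyl)oxiran-2-yl]-N-methoxy-N-methyl-3-(TES-oxy)butanamide | OC[C@H]1O[C@H]1[C@](C)(O[Si](CC)(CC)CC)CC(=O)N(C)OC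
F6 | step 15 | (3R)-3-[(2R,3S)-3-formyloxiran-2-yl]-N-methoxy-N-methyl-3-(TES-oxy)butanamide | O=C[C@H]1O[C@H]1[C@](C)(O[Si](CC)(CC)CC)CC(=O)N(C)OC
F7 | step 15 | C3–C4 coupled (3R)-allylic alcohol with C8 Weinreb amide, TBS ethers at C6 and C13, TES ether at C10 | C/C(=C/[C@H](O[Si](C)(C)C(C)(C)C)/C=C(\CO[Si](C)(C)C(C)(C)C)C(=O)OC)[C@@H](O)[C@H]1O[C@H]1[C@](C)(O[Si](CC)(CC)CC)CC(=O)N(C)OC
F8 | step 15 | 3-O-TBS ether of F7 | C/C(=C/[C@H](O[Si](C)(C)C(C)(C)C)/C=C(\CO[Si](C)(C)C(C)(C)C)C(=O)OC)[C@@H](O[Si](C)(C)C(C)(C)C)[C@H]1O[C@H]1[C@](C)(O[Si](CC)(CC)CC)CC(=O)N(C)OC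
F9 | step 15 | C8 aldehyde from F8 | C/C(=C/[C@H](O[Si](C)(C)C(C)(C)C)/C=C(\CO[Si](C)(C)C(C)(C)C)C(=O)OC)[C@@H](O[Si](C)(C)C(C)(C)C)[C@H]1O[C@H]1[C@](C)(O[Si](CC)(CC)CC)CC=O
F10 | step 15 | C13 primary alcohol from F9 | C/C(=C/[C@H](O[Si](C)(C)C(C)(C)C)/C=C(\CO)C(=O)OC)[C@@H](O[Si](C)(C)C(C)(C)C)[C@H]1O[C@H]1[C@](C)(O[Si](CC)(CC)CC)CC=O
F11 | step 15 | C13 bromide from F10 | C/C(=C/[C@H](O[Si](C)(C)C(C)(C)C)/C=C(\CBr)C(=O)OC)[C@@H](O[Si](C)(C)C(C)(C)C)[C@H]1O[C@H]1[C@](C)(O[Si](CC)(CC)CC)CC=O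
F12 | step 15 | methyl 2-[(1R,2S,3R,4Z,6S,7R,8R,10R)-3,6-bis(TBS-oxy)-1,2-epoxy-8-hydroxy-4,10-dimethyl-10-(TES-oxy)cyclodec-4-en-7-yl]prop-2-enoate | C=C(C(=O)OC)[C@H]1[C@@H](O[Si](C)(C)C(C)(C)C)/C=C(/C)[C@@H](O[Si](C)(C)C(C)(C)C)[C@H]2O[C@H]2[C@](C)(O[Si](CC)(CC)CC)C[C@H]1O
F13 | step 15 | 8-O-angelate of F12 | C=C(C(=O)OC)[C@H]1[C@@H](O[Si](C)(C)C(C)(C)C)/C=C(/C)[C@@H](O[Si](C)(C)C(C)(C)C)[C@H]2O[C@H]2[C@](C)(O[Si](CC)(CC)CC)C[C@H]1OC(=O)/C(C)=C\C
F14 | step 19 | methyl (3S,4R,6R)-4-(Ang-oxy)-6-hydroxy-3-[(1R,2Z)-1-hydroxy-3-iodobut-2-en-1-yl]-2-methylidene-6-[(2R,3R)-3-(PMB-oxymethyl)oxiran-2-yl]heptanoate | C=C(C(=O)OC)[C@@H]([C@@H](O)/C=C(/C)I)[C@H](OC(=O)/C(C)=C\C)C[C@@](C)(O)[C@@H]1O[C@@H]1COCc1ccc(OC)cc1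
F15 | step 19 | cis-fused α-methylene-γ-butyrolactone from F14 (C6 oxygen on C12; C10 hydroxyl, C3 PMB ether and alkenyl iodide retained) | C=C1C(=O)O[C@@H](/C=C(/C)I)[C@H]1[C@H](OC(=O)/C(C)=C\C)C[C@@](C)(O)[C@@H]2O[C@@H]2COCc2ccc(OC)cc2
F16 | step 19 | primary alcohol from F15 | C=C1C(=O)O[C@@H](/C=C(/C)I)[C@H]1[C@H](OC(=O)/C(C)=C\C)C[C@@](C)(O)[C@@H]2O[C@@H]2CO
F17 | step 19 | epoxy aldehyde from F16 | C=C1C(=O)O[C@@H](/C=C(/C)I)[C@H]1[C@H](OC(=O)/C(C)=C\C)C[C@@](C)(O)[C@@H]2O[C@@H]2C=O
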